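**Retrosynthetic overview**

1. Kazinol N comes from its ring-A TIPS ether. The 2H-pyran ring (ring C: O1–C2–C3=C4–C4a–C8a) is not closed as a six-membered ring. It is traced back to the 2,5-dihydrofuran ring of a spiro-fused cyclohexa-2,4-dienone and arises from it by a dienone–phenol 1,2-alkenyl shift (five- to six-membered ring expansion, a skeletal rearrangement that also re-aromatizes ring B).
2. Enabling feature: in ring B the phenolic carbon C8, the O1-bearing carbon C8a and the C4-bearing carbon C4a are contiguous. C8 can therefore be a dienone carbonyl and C8a an sp3 spiro carbon that holds both O1 and C4, with C4a as the ring CH that receives C4.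
3. The spirodienone is formed in the same flask by oxidative dearomatization of a phenol with an ortho (Z)-3-hydroxy-3-methylbut-1-enyl chain. That phenol is the MeLi ring-opening product of a 6-prenyl-7-(3-arylpropyl)coumarin, whose lactone is a temporary ring that fixes the Z alkene.
4. The coumarin comes from a B-alkyl Suzuki coupling of a coumarin 7-triflate with the 9-BBN adduct of a ring-A allylarene. The coumarin core is built from 5-bromo-2,4-dihydroxybenzaldehyde (Wittig/lactonization, then Stille prenylation).
5. Ring order: rings A and B are bought as arenes; lactone ring (step 3, opened in step 7); spiro dihydrofuran (step 8, transient); pyran ring C by ring expansion (step 8).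

Key step: step 8

Remark: the target has no stereocentre. The only stereochemical elements on the way are the Z alkene of the ring-opened coumarin and a transient spiro centre that forms as a racemate and disappears on aromatization. Both bromo-arene starting materials are taken as commercial.

**Route**

Step 1
Reactants: 1 4-bromo-3-methoxyphenol
Product: 2 (4-bromo-3-methoxyphenoxy)tri(propan-2-yl)silane
Conditions: TIPSCl, imidazole, DMF, rt
Reagents that add atoms: chlorotri(propan-2-yl)silane (TIPSCl), CC(C)[Si](Cl)(C(C)C)C(C)C
Why: Imidazole-promoted O-silylation of the phenol (silyl ether protection) should be clean, and the bulky TIPS ether is chosen because it should withstand the Pd couplings, MeLi and the oxidant and keep ring A from acting as a second oxidizable phenol.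

Step 2
Reactants: 2 (4-bromo-3-methoxyphenoxy)tri(propan-2-yl)silane
Product: 3 [3-methoxy-4-(prop-2-en-1-yl)phenoxy]tri(propan-2-yl)silane
Conditions: allylSnBu3, Pd(PPh3)4 (5 mol%), DMF, 90 °C
Reagents that add atoms: allyltributylstannane, C=CC[Sn](CCCC)(CCCC)CCCC
Why: Stille cross-coupling of the aryl bromide with the allylstannane (oxidative addition to zerovalent palladium, transmetalation, reductive elimination) should install the terminal alkene needed for hydroboration without touching the silyl ether.

Step 3
Reactants: 4 5-bromo-2,4-dihydroxybenzaldehyde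
Product: 6 6-bromo-7-hydroxy-2H-chromen-2-one, via cinnamate ester 5 (not isolated)
Conditions: Ph3P=CHCO2Et, PhNEt2, reflux (about 215 °C)
Reagents that add atoms: ethyl (triphenylphosphoranylidene)acetate, CCOC(=O)C=P(c1ccccc1)(c1ccccc1)c1ccccc1
Why: Wittig olefination of the aldehyde with the stabilized ylide gives the cinnamate, which at this temperature should undergo E/Z isomerization and intramolecular transesterification with the ortho hydroxyl, a standard route from 2,4-dihydroxybenzaldehydes to 7-hydroxycoumarins that fixes the cis geometry of the C3–C4 alkene inside the lactone ring.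

Step 4
Reactants: 6 6-bromo-7-hydroxy-2H-chromen-2-one
Product: 7 7-hydroxy-6-(3-methylbut-2-en-1-yl)-2H-chromen-2-one
Conditions: prenylSnBu3, Pd(PPh3)4 (10 mol%), DMF, 100 °C
Reagents that add atoms: tributyl(3-methylbut-2-en-1-yl)stannane, CC(C)=CC[Sn](CCCC)(CCCC)CCCC
Why: Stille cross-coupling of the aryl bromide with the prenylstannane should deliver the linear 3-methylbut-2-enyl group because reductive elimination takes place at the less hindered terminus of the allyl ligand, and the free phenol and the lactone are tolerated.

Step 5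
Reactants: 7 7-hydroxy-6-(3-methylbut-2-en-1-yl)-2H-chromen-2-one
Product: 8 6-(3-methylbut-2-en-1-yl)-2-oxo-2H-chromen-7-yl trifluoromethanesulfonate
Conditions: PhNTf2, Et3N, DMAP (cat.), CH2Cl2, 0 °C to rt
Reagents that add atoms: N-phenylbis(trifluoromethanesulfonimide), O=S(=O)(N(c1ccccc1)S(=O)(=O)C(F)(F)F)C(F)(F)F
Why: Base-mediated O-sulfonylation of the phenol with the mild triflyl donor (aryl triflate formation) should spare the prenyl alkene and turn C7 into a cross-coupling site activated by the electron-poor coumarin.

Step 6
Reactants: 3 [3-methoxy-4-(prop-2-en-1-yl)phenoxy]tri(propan-2-yl)silane; 8 6-(3-methylbut-2-en-1-yl)-2-oxo-2H-chromen-7-yl trifluoromethanesulfonate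
Product: 10 7-{3-[2-methoxy-4-(triisopropylsilyloxy)phenyl]propyl}-6-(3-methylbut-2-en-1-yl)-2H-chromen-2-one, via B-alkyl-9-BBN adduct 9 (not isolated)
Conditions: 3, 9-BBN (0.95 equiv relative to 3), THF, 0 °C to rt; then 8, PdCl2(dppf) (5 mol%), K3PO4 (3 M aq.), DMF, 50 °C
Reagents that add atoms: none
Why: Anti-Markovnikov hydroboration of the terminal alkene with 9-BBN followed by B-alkyl Suzuki–Miyaura coupling with the aryl triflate should forge the sp3–sp2 bond of the 1,3-diarylpropane at the final oxidation level, so that no later hydrogenation has to distinguish the prenyl and lactone alkenes, and the borane is consumed before the prenylated triflate is added.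

Step 7
Reactants: 10 7-{3-[2-methoxy-4-(triisopropylsilyloxy)phenyl]propyl}-6-(3-methylbut-2-en-1-yl)-2H-chromen-2-one
Product: 11 2-[(1Z)-3-hydroxy-3-methylbut-1-en-1-yl]-5-{3-[2-methoxy-4-(triisopropylsilyloxy)phenyl]propyl}-4-(3-methylbut-2-en-1-yl)phenol
Conditions: MeLi (3.5 equiv), THF, −78 to −20 °C; aq. NH4Cl, 0 °C; used at once
Reagents that add atoms: methyllithium, [Li]C
Why: Twofold 1,2-addition of MeLi to the lactone carbonyl (acyl substitution to the enone, then addition to the ketone) should open the temporary pyranone ring to the phenol and the tertiary allylic alcohol, the Z geometry of the alkene being inherited from the ring alkene, and the neutral cold work-up is meant to prevent acid-catalysed cyclodehydration.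

Step 8
Reactants: 11 2-[(1Z)-3-hydroxy-3-methylbut-1-en-1-yl]-5-{3-[2-methoxy-4-(triisopropylsilyloxy)phenyl]propyl}-4-(3-methylbut-2-en-1-yl)phenol
Product: 13 6-{3-[2-methoxy-4-(triisopropylsilyloxy)phenyl]propyl}-2,2-dimethyl-5-(3-methylbut-2-en-1-yl)-2H-chromen-8-ol, via spirodienone 12 (not isolated)
Conditions: PhI(OAc)2 (1.0 equiv), CH2Cl2, −40 °C; then BF3·OEt2 (0.3 equiv), −40 to 0 °C
Reagents that add atoms: none
Why: Ligand exchange of the phenol on trivalent iodine and attack of the tertiary hydroxyl on the alkenyl-bearing ortho carbon, with loss of iodobenzene and acetate, should give the spiro-fused cyclohexa-2,4-dienone 12 (hypervalent-iodine oxidative dearomatization, ortho-spiroetherification). BF3 then activates the dienone carbonyl, the resulting hydroxycyclohexadienyl cation carries positive charge on the ring CH next to the spiro carbon, and the alkenyl carbon of the dihydrofuran (the future C4) shifts onto it, so that the five-membered ring becomes the fused six-membered pyran and loss of the proton restores the arene (dienone–phenol rearrangement; closest precedent is the acid-promoted ring expansion of spiro[4.5]decadienones to tetralinols and of quinol spiro-ethers to chromans). The only ring closed is the spiro dihydrofuran (5-exo-trig C–O closure); the pyran is not closed but arises from it by migration of the C4–C(spiro) bond. The spiro carbon of 12 is the one new stereocentre, it forms as a racemate and is erased on aromatization, so no stereocontrol is needed. The step needs ortho over para capture, secured by the Z alkene that holds the hydroxyl over the ortho carbon while the prenyl-bearing para carbon offers only intermolecular attack, and carbon over oxygen migration, secured because the sp2 carbon can migrate through a bridged cation and leaves an oxygen-stabilized cation whereas the ether oxygen cannot bridge. The oxidant is limited to 1.0 equivalent and is consumed before the acid is added, so that the electron-rich product phenol and the prenyl alkene should never meet acid-activated trivalent iodine.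

Step 9
Reactants: 13 6-{3-[2-methoxy-4-(triisopropylsilyloxy)phenyl]propyl}-2,2-dimethyl-5-(3-methylbut-2-en-1-yl)-2H-chromen-8-ol
Product: 14 Kazinol N (6-[3-(4-hydroxy-2-methoxyphenyl)propyl]-2,2-dimethyl-5-(3-methylbut-2-en-1-yl)-2H-chromen-8-ol)
Conditions: Bu4NF (1.5 equiv), AcOH (1.5 equiv), THF, 0 °C
Reagents that add atoms: none
Why: Fluoride-induced cleavage of the aryl silyl ether (desilylation), buffered with AcOH so that no phenoxide is exposed to air, should release the ring-A phenol without affecting the chromene or the prenyl group.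

**Compound list**

1 | 4-bromo-3-methoxyphenol | COc1cc(O)ccc1Br | starting material
2 | (4-bromo-3-methoxyphenoxy)tri(propan-2-yl)silane | COc1cc(O[Si](C(C)C)(C(C)C)C(C)C)ccc1Br | intermediate
3 | [3-methoxy-4-(prop-2-en-1-yl)phenoxy]tri(propan-2-yl)silane | COc1cc(O[Si](C(C)C)(C(C)C)C(C)C)ccc1CC=C | intermediate
4 | 5-bromo-2,4-dihydroxybenzaldehyde | O=Cc1cc(Br)c(O)cc1O | starting material
5 | ethyl (2E)-3-(5-bromo-2,4-dihydroxyphenyl)prop-2-enoate (not isolated; isomerizes to Z and lactonizes) | CCOC(=O)/C=C/c1cc(Br)c(O)cc1O | intermediate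
6 | 6-bromo-7-hydroxy-2H-chromen-2-one | O=c1ccc2cc(Br)c(O)cc2o1 | intermediate
7 | 7-hydroxy-6-(3-methylbut-2-en-1-yl)-2H-chromen-2-one | CC(C)=CCc1cc2ccc(=O)oc2cc1O | intermediate
8 | 6-(3-methylbut-2-en-1-yl)-2-oxo-2H-chromen-7-yl trifluoromethanesulfonate | CC(C)=CCc1cc2ccc(=O)oc2cc1OS(=O)(=O)C(F)(F)F | intermediate
9 | 9-{3-[2-methoxy-4-(triisopropylsilyloxy)phenyl]propyl}-9-borabicyclo[3.3.1]nonane (not isolated) | COc1cc(O[Si](C(C)C)(C(C)C)C(C)C)ccc1CCCB1C2CCCC1CCC2 | intermediate
10 | 7-{3-[2-methoxy-4-(triisopropylsilyloxy)phenyl]propyl}-6-(3-methylbut-2-en-1-yl)-2H-chromen-2-one | COc1cc(O[Si](C(C)C)(C(C)C)C(C)C)ccc1CCCc1cc2oc(=O)ccc2cc1CC=C(C)C | intermediate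
11 | 2-[(1Z)-3-hydroxy-3-methylbut-1-en-1-yl]-5-{3-[2-methoxy-4-(triisopropylsilyloxy)phenyl]propyl}-4-(3-methylbut-2-en-1-yl)phenol | COc1cc(O[Si](C(C)C)(C(C)C)C(C)C)ccc1CCCc1cc(O)c(/C=C\C(C)(C)O)cc1CC=C(C)C | intermediate
12 | 8-{3-[2-methoxy-4-(triisopropylsilyloxy)phenyl]propyl}-2,2-dimethyl-9-(3-methylbut-2-en-1-yl)-1-oxaspiro[4.5]deca-3,7,9-trien-6-one (racemic spiro centre, not isolated) | CC1(C)C=CC2(O1)C=C(CC=C(C)C)C(CCCc1ccc(O[Si](C(C)C)(C(C)C)C(C)C)cc1OC)=CC2=O | intermediate
13 | 6-{3-[2-methoxy-4-(triisopropylsilyloxy)phenyl]propyl}-2,2-dimethyl-5-(3-methylbut-2-en-1-yl)-2H-chromen-8-ol | COc1cc(O[Si](C(C)C)(C(C)C)C(C)C)ccc1CCCc1cc(O)c2c(c1CC=C(C)C)C=CC(C)(C)O2 | intermediate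
14 | Kazinol N, 6-[3-(4-hydroxy-2-methoxyphenyl)propyl]-2,2-dimethyl-5-(3-methylbut-2-en-1-yl)-2H-chromen-8-ol | COc1cc(O)ccc1CCCc1cc(O)c2c(c1CC=C(C)C)C=CC(C)(C)O2 | target

**Step count and risks**

Total steps: 9. Longest linear sequence: 7 (steps 3 to 9, from 4).

Steps most likely to fail:

Step 8. The oxidized phenol may be captured at the prenyl-bearing para carbon by acetate instead of spirocyclizing. The diol may cyclodehydrate before it is oxidized. In the shift, the allylic C–O bond of the spiro ether may ionize faster than the alkenyl group migrates. The fallback sets out from 10 and comes back at 13. It moves the ring expansion to the lactone oxidation level, where no ionizable allylic ether exists and the internal nucleophile is a carboxylate. Coumarin 10 would be saponified (LiOH, THF–H2O, 0 °C) to the dilithium (Z)-coumarinate F1. Without acidification, F1 would be oxidized (PhI(OAc)2, NaHCO3, MeCN–H2O, 0 °C) to the spiro-butenolide dienone F2. Acid (TfOH or BF3·OEt2, CH2Cl2) should expand the butenolide by the same 1,2-alkenyl shift to the 1,2-transposed 8-hydroxycoumarin F3. MeLi should open F3 to the catechol triol F4, and mild acid (PPTS, CH2Cl2) should cyclodehydrate F4 to 13, since only the hydroxyl ortho to the side chain can close.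

Step 7. Conjugate addition of MeLi to the coumarin may compete, and the Z-diol may lose water to the phenol-free 2,2-dimethylchromene during work-up and handling. The fallback sets out from 10 and comes back at 11. The lactone would be opened with the phenol masked: NaOMe in MeOH–THF at 0 °C with allyl bromide present should trap the ring-opened phenoxide as methyl (Z)-cinnamate allyl ether F5. MeLi (THF, −78 °C) should convert the ester into the tertiary alcohol allyl ether F6, which cannot cyclodehydrate and can be purified. Deallylation with Pd(PPh3)4 (cat.) and morpholine in THF at rt should release 11 under neutral conditions directly before step 8.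

Step 4. Coupling through the more substituted terminus of the prenyl group would give the 1,1-dimethylallyl isomer, and oxidative addition next to the free phenol may be sluggish. The fallback sets out from 6 and comes back at 7. Stille coupling with allylSnBu3 (Pd(PPh3)4, DMF, 90 °C), which has no regiochemical ambiguity, should give 6-allyl-7-hydroxycoumarin F7. Olefin cross-metathesis of F7 with 2-methylbut-2-ene (second-generation Grubbs catalyst, CH2Cl2, 40 °C) should then build the prenyl group of 7.

**Further compounds**

F1 | step 8 | dilithium (2Z)-3-[4-{3-[2-methoxy-4-(triisopropylsilyloxy)phenyl]propyl}-5-(3-methylbut-2-en-1-yl)-2-oxidophenyl]prop-2-enoate | [Li+].[Li+].[O-]C(=O)/C=C\c1cc(CC=C(C)C)c(CCCc2ccc(O[Si](C(C)C)(C(C)C)C(C)C)cc2OC)cc1[O-]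
F2 | step 8 | 8-{3-[2-methoxy-4-(triisopropylsilyloxy)phenyl]propyl}-9-(3-methylbut-2-en-1-yl)-1-oxaspiro[4.5]deca-3,7,9-triene-2,6-dione (racemic) | O=C1C=CC2(O1)C=C(CC=C(C)C)C(CCCc1ccc(O[Si](C(C)C)(C(C)C)C(C)C)cc1OC)=CC2=O
F3 | step 8 | 8-hydroxy-6-{3-[2-methoxy-4-(triisopropylsilyloxy)phenyl]propyl}-5-(3-methylbut-2-en-1-yl)-2H-chromen-2-one | COc1cc(O[Si](C(C)C)(C(C)C)C(C)C)ccc1CCCc1cc(O)c2oc(=O)ccc2c1CC=C(C)C
F4 | step 8 | 3-[(1Z)-3-hydroxy-3-methylbut-1-en-1-yl]-5-{3-[2-methoxy-4-(triisopropylsilyloxy)phenyl]propyl}-4-(3-methylbut-2-en-1-yl)benzene-1,2-diol | COc1cc(O[Si](C(C)C)(C(C)C)C(C)C)ccc1CCCc1cc(O)c(O)c(/C=C\C(C)(C)O)c1CC=C(C)C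
F5 | step 7 | methyl (2Z)-3-[2-(allyloxy)-4-{3-[2-methoxy-4-(triisopropylsilyloxy)phenyl]propyl}-5-(3-methylbut-2-en-1-yl)phenyl]prop-2-enoate | COC(=O)/C=C\c1cc(CC=C(C)C)c(CCCc2ccc(O[Si](C(C)C)(C(C)C)C(C)C)cc2OC)cc1OCC=C
F6 | step 7 | (3Z)-4-[2-(allyloxy)-4-{3-[2-methoxy-4-(triisopropylsilyloxy)phenyl]propyl}-5-(3-methylbut-2-en-1-yl)phenyl]-2-methylbut-3-en-2-ol | CC(C)(O)/C=C\c1cc(CC=C(C)C)c(CCCc2ccc(O[Si](C(C)C)(C(C)C)C(C)C)cc2OC)cc1OCC=C
F7 | step 4 | 6-allyl-7-hydroxy-2H-chromen-2-one | C=CCc1cc2ccc(=O)oc2cc1O
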